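**Retrosynthetic overview**

1. The route rests on C2 of the cembranolide: this lactone O–CH carbon is allylic (bonded to C3 of the E C3=C4 alkene in the 14-membered carbocycle C1–C14) and lies three bonds from the C16 carbonyl (O–C2–C1–C15–C16), so one alkenyl-metal/aldehyde union at C2–C3 can close the carbocycle and supply the oxygen of the cis-fused five-membered lactone.
2. Key disconnection C2–C3: seco ester 21 (C3 alkenyl iodide, C2 aldehyde, C16 methyl ester) → electroreductive chromium/nickel alkenylation; the carbocycle forms first, the γ-lactone follows in the same operation (23).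
3. After the key step: C17 methylene on C15, C13 desilylation, C13–OH-directed epoxidation of C11=C12 (erythro), Mitsunobu acetylation with inversion at C13 (threo epoxy acetate).
4. Before the key step: C1 by catalyst-controlled nitromethane addition (nitromethane carbon = C2, unmasked by a Nef reaction) to an enal made by cross-metathesis (C15, C16); C13 by asymmetric allylation (C14, C1).
5. C3–C13 chain: nerol (C6–C13, Z C7=C8) + 1-(trimethylsilyl)propyne (C3–C5), carboalumination–iodination (E C3=C4 iodide, C4 methyl), SeO2 oxidation of the E-methyl group to C13.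

Key step: step 14

Remark 1: cembrane numbering is used throughout (C1 ring-fusion CH, C2 lactone OCH, C15=C17H2, C16 lactone C=O); the CIP letters at C2 and C12 change between some intermediates through priority changes only, not through inversion.
Remark 2: vanadium-directed epoxidation of a 2-methyl allylic alcohol is erythro-selective, whereas the target is threo at C12/C13; C13 is therefore carried as the 13S silyl ether and inverted in the last step, and C1 is set by a catalyst so that it does not depend on C13.
Remark 3: it is assumed that the (S)-configured oxazoline–sulfonamide ligand is the antipode that directs alkenyl addition to the Si face of the C2 aldehyde; if not, its mirror image is used.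

**Route**

Step 1
Reactants: 1 nerol
Product: 2 neryl bromide [(2Z)-1-bromo-3,7-dimethylocta-2,6-diene]
Conditions: PBr3 (0.4 equiv), pyridine (cat.), Et2O, −10 °C
Reagents that add atoms: phosphorus tribromide, BrP(Br)Br
Why: SN2 displacement of the phosphite ester formed in situ by bromide at low temperature converts the primary allylic alcohol into the bromide without allylic transposition or Z-to-E isomerisation (alcohol-to-bromide substitution with PBr3).

Step 2
Reactants: 3 1-(trimethylsilyl)propyne; 2 neryl bromide
Product: 5 (5Z)-6,10-dimethyl-1-(trimethylsilyl)undeca-5,9-dien-1-yne, via propargyllithium 4 (not isolated)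
Conditions: n-BuLi, THF, −78 → −20 °C; then 2, −78 °C → rt
Reagents that add atoms: none
Why: Propargylic lithiation followed by SN2 alkylation of the primary allylic bromide (propargylation with a silyl-capped propargyl anion, the silyl group suppressing the allenyl mode) joins C5 to C6 and leaves the Z alkene untouched.

Step 3
Reactants: 5 silylated enyne
Product: 6 (5Z)-6,10-dimethylundeca-5,9-dien-1-yne
Conditions: K2CO3 (cat.), MeOH, rt
Reagents that add atoms: none
Why: Base-catalysed protodesilylation of the alkynylsilane by methanol (Si–C(sp) cleavage) frees the terminal alkyne needed for carbometallation.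

Step 4
Reactants: 6 terminal enyne
Product: 8 (1E,5Z)-1-iodo-2,6,10-trimethylundeca-1,5,9-triene, via alkenylalane 7 (not isolated)
Conditions: AlMe3 (2.5 equiv), Cp2ZrCl2 (0.25 equiv), DCM, 0 °C → rt; then I2, THF, −30 → 0 °C; aq. HCl
Reagents that add atoms: trimethylaluminium, C[Al](C)C; iodine, [I][I]
Why: Negishi zirconium-catalysed carboalumination adds methyl and aluminium syn across the terminal alkyne with methyl on the internal carbon, and iodinolysis of the C–Al bond with retention fixes the E geometry of the C3=C4 iodoalkene, the isolated trisubstituted alkenes being inert to AlMe3/Cp2ZrCl2.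

Step 5
Reactants: 8 iodotriene
Product: 9 (2E,6Z,10E)-11-iodo-2,6,10-trimethylundeca-2,6,10-trien-1-ol
Conditions: SeO2 (0.3 equiv), t-BuOOH (3 equiv), salicylic acid (0.1 equiv), DCM, 0 °C → rt
Reagents that add atoms: selenium dioxide, O=[Se]=O; tert-butyl hydroperoxide, CC(C)(C)OO
Why: Catalytic SeO2/t-BuOOH allylic oxidation (ene reaction then [2,3]-sigmatropic shift) should favour the terminal isopropylidene group as the most accessible electron-rich alkene and, by the usual rule, its E-methyl group, giving the E-allylic alcohol at C13, while the iodoalkene is electronically deactivated and C7=C8 reacts more slowly (run to partial conversion).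

Step 6
Reactants: 9 allylic alcohol
Product: 10 (2E,6Z,10E)-11-iodo-2,6,10-trimethylundeca-2,6,10-trienal
Conditions: MnO2 (excess), DCM, rt
Reagents that add atoms: none
Why: Allylic alcohol oxidation with MnO2 is selective for the activated carbinol and gives the E-enal without over-oxidation or alkene isomerisation.

Step 7
Reactants: 10 enal
Product: 12 (4S,5E,9Z,13E)-14-iodo-5,9,13-trimethyltetradeca-1,5,9,13-tetraen-4-ol, via borinate ester 11 (not isolated)
Conditions: (−)-Ipc2B(allyl) (1.3 equiv, salt-free), Et2O, −78 °C; then NaOH, H2O2, 0 °C → rt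
Reagents that add atoms: (−)-B-allyldiisopinocampheylborane, C=CCB([C@@H]1C[C@@H]2C[C@H]([C@H]1C)C2(C)C)[C@@H]1C[C@@H]2C[C@H]([C@H]1C)C2(C)C
Why: Brown allylboration through a closed chair transition state: the isopinocampheyl groups of the (+)-α-pinene-derived reagent deliver allyl to the Si face of the aldehyde in a 1,2-addition, which sets C13 as S under reagent control, and alkaline peroxide cleaves the borinate.

Step 8
Reactants: 12 homoallylic alcohol
Product: 13 tert-butyl{[(4S,5E,9Z,13E)-14-iodo-5,9,13-trimethyltetradeca-1,5,9,13-tetraen-4-yl]oxy}dimethylsilane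
Conditions: TBSCl, imidazole, DMF, rt
Reagents that add atoms: tert-butyldimethylsilyl chloride, CC(C)(C)[Si](C)(C)Cl
Why: Imidazole-promoted silylation of the secondary alcohol (silyl ether formation) masks C13–OH up to the end game and does not touch the stereocentre.

Step 9
Reactants: 13 silyl ether; 14 (E)-crotonaldehyde
Product: 15 (2E,5S,6E,10Z,14E)-5-[(tert-butyldimethylsilyl)oxy]-15-iodo-6,10,14-trimethylpentadeca-2,6,10,14-tetraenal
Conditions: 14 (5 equiv), second-generation Hoveyda–Grubbs catalyst (5 mol%), DCM, 40 °C
Reagents that add atoms: none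
Why: Olefin cross-metathesis between the only monosubstituted alkene and the electron-poor partner crotonaldehyde gives the E-enal with loss of propene, because the trisubstituted alkenes and the hindered iodoalkene do not engage the ruthenium carbene.

Step 10
Reactants: 15 enal; 16 nitromethane
Product: 17 (3S,5S,6E,10Z,14E)-5-[(tert-butyldimethylsilyl)oxy]-15-iodo-6,10,14-trimethyl-3-(nitromethyl)pentadeca-6,10,14-trienal
Conditions: 16 (5 equiv), (R)-α,α-diphenylprolinol trimethylsilyl ether (20 mol%), PhCO2H (20 mol%), MeOH, rt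
Reagents that add atoms: none
Why: Asymmetric Michael addition by iminium-ion catalysis: in the E-iminium ion of the enal the diphenyl(silyloxy)methyl group of the (R)-catalyst blocks one face, so the nitronate adds to the other face of the β-carbon and sets C1 as S under catalyst control, independent of the remote C13 centre.

Step 11
Reactants: 17 nitro aldehyde
Product: 18 (3S,5S,6E,10Z,14E)-5-[(tert-butyldimethylsilyl)oxy]-15-iodo-6,10,14-trimethyl-3-(nitromethyl)pentadeca-6,10,14-trienoic acid
Conditions: NaClO2, NaH2PO4, 2-methyl-2-butene, t-BuOH/H2O, 0 °C → rt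
Reagents that add atoms: sodium chlorite, [Na+].[O-]Cl=O
Why: Pinnick oxidation (chlorous acid, with 2-methyl-2-butene as hypochlorite scavenger) takes the aldehyde to the acid at pH 3–4 without touching the alkenes, the iodoalkene, the silyl ether or the nitro group.

Step 12
Reactants: 18 nitro acid
Product: 19 methyl (3S,5S,6E,10Z,14E)-5-[(tert-butyldimethylsilyl)oxy]-15-iodo-6,10,14-trimethyl-3-(nitromethyl)pentadeca-6,10,14-trienoate
Conditions: Me3SiCHN2, PhMe/MeOH, 0 °C
Reagents that add atoms: trimethylsilyldiazomethane, C[Si](C)(C)C=[N+]=[N-]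
Why: Esterification with trimethylsilyldiazomethane (protonation by the acid, then SN2 methyl transfer from the diazonium ion) is far faster for the carboxylic acid than any O-methylation of the weakly acidic nitroalkane.

Step 13
Reactants: 19 nitro ester
Product: 21 methyl (3S,5S,6E,10Z,14E)-5-[(tert-butyldimethylsilyl)oxy]-3-formyl-15-iodo-6,10,14-trimethylpentadeca-6,10,14-trienoate, via sodium nitronate 20 (not isolated)
Conditions: NaOMe, MeOH, 0 °C; then aq. TiCl3, NH4OAc (pH 5–6), THF, 0 °C → rt
Reagents that add atoms: water, O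
Why: Reductive Nef reaction: the nitronate is reduced by trivalent titanium to the imine, which hydrolyses in the buffer to the C2 aldehyde under conditions mild enough to keep the α-centre C1, the methyl ester, the silyl ether and the iodoalkene.

Step 14
Reactants: 21 seco aldehyde ester (C3 alkenyl iodide; C2 aldehyde; C16 methyl ester)
Product: 23 cis-fused γ-lactone of 2-[(1S,2R,3E,7Z,11E,13S)-13-[(tert-butyldimethylsilyl)oxy]-2-hydroxy-4,8,12-trimethylcyclotetradeca-3,7,11-trien-1-yl]acetic acid, via hydroxy ester 22 (not isolated)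
Conditions: CrCl3 (20 mol%), (S)-N-[2-(4-tert-butyl-4,5-dihydrooxazol-2-yl)-6-methylphenyl]methanesulfonamide (24 mol%), Et3N (24 mol%), NiCl2·dme (5 mol%), Cp2ZrCl2 (1.5 equiv), LiCl, n-Bu4NPF6, MeCN/THF, undivided cell, Al anode, carbon-felt cathode, constant current, slow addition of 21 (final 2 mM), rt; then aq. potassium sodium tartrate; PPTS (cat.), PhMe, 40 °C
Reagents that add atoms: none
Why: Proposed new method: oxidative addition of the C3–I bond to zerovalent nickel (retention of the E geometry), transfer of the alkenyl group to chromium and carbonyl addition of the alkenylchromium species to the C2 aldehyde make up the bond-forming sequence, while Cp2ZrCl2 takes the alkoxide off chromium and the trivalent chromium so released is reduced again to the divalent state at the cathode, so that both metals turn over. The closest known reactions are the chromium-catalysed electroreductive Nozaki–Hiyama–Kishi coupling of alkenyl halides with aldehydes and the stoichiometric nickel/chromium macrocyclisation; their combination in a ring closure with in-line lactonisation has not been shown. The 14-membered carbocycle closes by intramolecular 1,2-addition of C3 to C2 at high dilution, and the γ-lactone then closes by 5-exo-trig attack of the C2 oxygen on the C16 ester carbonyl with loss of methanol, completed by the mild acid treatment. C2 is the only new stereocentre: Si-face attack, which gives the cis ring fusion (H1 and H2 syn), is assigned to the chromium-bound chiral sulfonamide ligand, because the α-centre C1 carries two methylene arms of similar size and offers no reliable 1,2-induction. The step needs the aldehyde to react in preference to the ester and needs C1 and the alkene geometries to survive; the non-basic medium, the use of Cp2ZrCl2 instead of a chlorosilane (no enol silyl ether at C1) and the inertness of isolated trisubstituted alkenes and of the silyl ether towards alkenylchromium should secure this.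

Step 15
Reactants: 23 saturated lactone
Product: 26 cis-fused γ-lactone of 2-[(1S,2S,3E,7Z,11E,13S)-13-[(tert-butyldimethylsilyl)oxy]-2-hydroxy-4,8,12-trimethylcyclotetradeca-3,7,11-trien-1-yl]prop-2-enoic acid, via Mannich base 24 (not isolated), via ammonium iodide 25 (not isolated)
Conditions: LiN(SiMe3)2, THF, −78 °C; CH2=NMe2+ I−, −78 °C → rt; then MeI, MeOH, rt; then aq. NaHCO3, DCM, rt
Reagents that add atoms: Eschenmoser's salt (dimethylmethylideneammonium iodide), C=[N+](C)C.[I-]
Why: Mannich-type α-methylenation: the lactone lithium enolate at C15 is aminomethylated by Eschenmoser's salt, and quaternisation followed by E1cB loss of trimethylamine gives the exocyclic C15=C17 alkene, no stereocentre being affected since C1 is not enolisable.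

Step 16
Reactants: 26 α-methylene lactone silyl ether
Product: 27 cis-fused γ-lactone of 2-[(1S,2S,3E,7Z,11E,13S)-2,13-dihydroxy-4,8,12-trimethylcyclotetradeca-3,7,11-trien-1-yl]prop-2-enoic acid (lactone through O2)
Conditions: HF·pyridine, pyridine, THF, 0 °C → rt
Reagents that add atoms: none
Why: Fluoride-driven cleavage of the Si–O bond (desilylation) under pyridine-buffered conditions frees the C13 alcohol and leaves the α-methylene lactone and the allylic lactone C2–O bond intact.

Step 17
Reactants: 27 (13S)-allylic alcohol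
Product: 28 cis-fused γ-lactone of 2-[(1S,2S,3E,7Z,11S,12S,13S)-11,12-epoxy-2,13-dihydroxy-4,8,12-trimethylcyclotetradeca-3,7-dien-1-yl]prop-2-enoic acid (lactone through O2)
Conditions: VO(acac)2 (5 mol%), t-BuOOH (1.5 equiv, decane solution), DCM, 0 °C → rt
Reagents that add atoms: tert-butyl hydroperoxide, CC(C)(C)OO
Why: Hydroxyl-directed vanadium-catalysed epoxidation: the C13 vanadate ester delivers the peroxide oxygen only to the allylic C11=C12 alkene (C3=C4 and C7=C8 lack a directing group and C15=C17 is electron-poor), through a transition state with an O–C13–C12=C11 dihedral angle near 45° in which H13 rather than C14 lies beside the C12 methyl group (A(1,2) strain), so the erythro epoxy alcohol with the target's C11 and C12 configuration should form, the same outer face being favoured by peripheral attack on the macrocycle.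

Step 18
Reactants: 28 erythro epoxy alcohol
Product: 29 (1S,2S,3E,7Z,11S,12R,13R)-13-acetoxy-11,12-epoxycembra-3,7,15(17)-trien-16,2-olide (CNP0146076.3)
Conditions: PPh3, DIAD, THF, 0 °C (betaine pre-formed); then 28, AcOH, 0 °C → rt
Reagents that add atoms: acetic acid, CC(=O)O
Why: Mitsunobu esterification: acetate displaces the C13 oxyphosphonium group by SN2 with inversion, converting the erythro (13S) alcohol into the threo (13R) acetate of the target, and pre-forming the betaine keeps free PPh3 away from the α-methylene lactone.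

**Compound list**

1 | nerol, (2Z)-3,7-dimethylocta-2,6-dien-1-ol | CC(C)=CCC/C(C)=C\CO | starting material
2 | neryl bromide, (2Z)-1-bromo-3,7-dimethylocta-2,6-diene | CC(C)=CCC/C(C)=C\CBr | intermediate
3 | 1-(trimethylsilyl)propyne | CC#C[Si](C)(C)C | starting material
4 | 3-lithio-1-(trimethylsilyl)propyne (not isolated) | [Li]CC#C[Si](C)(C)C | intermediate
5 | (5Z)-6,10-dimethyl-1-(trimethylsilyl)undeca-5,9-dien-1-yne | C[Si](C)(C)C#CCC/C=C(/C)CCC=C(C)C | intermediate
6 | (5Z)-6,10-dimethylundeca-5,9-dien-1-yne | C#CCC/C=C(/C)CCC=C(C)C | intermediate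
7 | dimethyl[(1E,5Z)-2,6,10-trimethylundeca-1,5,9-trien-1-yl]alane (not isolated) | C[Al](C)/C=C(\C)CC/C=C(/C)CCC=C(C)C | intermediate
8 | (1E,5Z)-1-iodo-2,6,10-trimethylundeca-1,5,9-triene | I/C=C(\C)CC/C=C(/C)CCC=C(C)C | intermediate
9 | (2E,6Z,10E)-11-iodo-2,6,10-trimethylundeca-2,6,10-trien-1-ol | I/C=C(\C)CC/C=C(/C)CC/C=C(\C)CO | intermediate
10 | (2E,6Z,10E)-11-iodo-2,6,10-trimethylundeca-2,6,10-trienal | I/C=C(\C)CC/C=C(/C)CC/C=C(\C)C=O | intermediate
11 | diisopinocampheylborinate of alcohol 12 (not isolated) | I/C=C(\C)CC/C=C(/C)CC/C=C(\C)[C@@H](OB([C@@H]1C[C@@H]2C[C@H]([C@H]1C)C2(C)C)[C@@H]1C[C@@H]2C[C@H]([C@H]1C)C2(C)C)CC=C | intermediate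
12 | (4S,5E,9Z,13E)-14-iodo-5,9,13-trimethyltetradeca-1,5,9,13-tetraen-4-ol | I/C=C(\C)CC/C=C(/C)CC/C=C(\C)[C@@H](O)CC=C | intermediate
13 | tert-butyl{[(4S,5E,9Z,13E)-14-iodo-5,9,13-trimethyltetradeca-1,5,9,13-tetraen-4-yl]oxy}dimethylsilane | I/C=C(\C)CC/C=C(/C)CC/C=C(\C)[C@@H](O[Si](C)(C)C(C)(C)C)CC=C | intermediate
14 | (E)-crotonaldehyde | C/C=C/C=O | starting material
15 | (2E,5S,6E,10Z,14E)-5-[(tert-butyldimethylsilyl)oxy]-15-iodo-6,10,14-trimethylpentadeca-2,6,10,14-tetraenal | I/C=C(\C)CC/C=C(/C)CC/C=C(\C)[C@@H](O[Si](C)(C)C(C)(C)C)C/C=C/C=O | intermediate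
16 | nitromethane | C[N+](=O)[O-] | starting material
17 | (3S,5S,6E,10Z,14E)-5-[(tert-butyldimethylsilyl)oxy]-15-iodo-6,10,14-trimethyl-3-(nitromethyl)pentadeca-6,10,14-trienal | I/C=C(\C)CC/C=C(/C)CC/C=C(\C)[C@@H](O[Si](C)(C)C(C)(C)C)C[C@@H](CC=O)C[N+](=O)[O-] | intermediate
18 | (3S,5S,6E,10Z,14E)-5-[(tert-butyldimethylsilyl)oxy]-15-iodo-6,10,14-trimethyl-3-(nitromethyl)pentadeca-6,10,14-trienoic acid | I/C=C(\C)CC/C=C(/C)CC/C=C(\C)[C@@H](O[Si](C)(C)C(C)(C)C)C[C@@H](CC(=O)O)C[N+](=O)[O-] | intermediate
19 | methyl (3S,5S,6E,10Z,14E)-5-[(tert-butyldimethylsilyl)oxy]-15-iodo-6,10,14-trimethyl-3-(nitromethyl)pentadeca-6,10,14-trienoate | I/C=C(\C)CC/C=C(/C)CC/C=C(\C)[C@@H](O[Si](C)(C)C(C)(C)C)C[C@@H](CC(=O)OC)C[N+](=O)[O-] | intermediate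
20 | sodium nitronate of 19 (not isolated) | I/C=C(\C)CC/C=C(/C)CC/C=C(\C)[C@@H](O[Si](C)(C)C(C)(C)C)C[C@@H](CC(=O)OC)C=[N+]([O-])[O-].[Na+] | intermediate
21 | methyl (3S,5S,6E,10Z,14E)-5-[(tert-butyldimethylsilyl)oxy]-3-formyl-15-iodo-6,10,14-trimethylpentadeca-6,10,14-trienoate (key-step precursor; chain C3 = cembrane C1, chain C5 = cembrane C13) | I/C=C(\C)CC/C=C(/C)CC/C=C(\C)[C@@H](O[Si](C)(C)C(C)(C)C)C[C@@H](CC(=O)OC)C=O | intermediate
22 | methyl 2-[(1S,2R,3E,7Z,11E,13S)-13-[(tert-butyldimethylsilyl)oxy]-2-hydroxy-4,8,12-trimethylcyclotetradeca-3,7,11-trien-1-yl]acetate (not isolated) | O[C@H]1/C=C(\C)CC/C=C(/C)CC/C=C(\C)[C@@H](O[Si](C)(C)C(C)(C)C)C[C@H]1CC(=O)OC | intermediate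
23 | cis-fused γ-lactone of 2-[(1S,2R,3E,7Z,11E,13S)-13-[(tert-butyldimethylsilyl)oxy]-2-hydroxy-4,8,12-trimethylcyclotetradeca-3,7,11-trien-1-yl]acetic acid (key-step product) | O=C1O[C@H]2/C=C(\C)CC/C=C(/C)CC/C=C(\C)[C@@H](O[Si](C)(C)C(C)(C)C)C[C@H]2C1 | intermediate
24 | C15-(dimethylaminomethyl) derivative of lactone 23, C15 epimers (not isolated) | CN(C)CC1C(=O)O[C@H]2/C=C(\C)CC/C=C(/C)CC/C=C(\C)[C@@H](O[Si](C)(C)C(C)(C)C)C[C@@H]12 | intermediate
25 | C15-(trimethylammoniomethyl) derivative of lactone 23, iodide salt (not isolated) | C[N+](C)(C)CC1C(=O)O[C@H]2/C=C(\C)CC/C=C(/C)CC/C=C(\C)[C@@H](O[Si](C)(C)C(C)(C)C)C[C@@H]12.[I-] | intermediate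
26 | cis-fused γ-lactone of 2-[(1S,2S,3E,7Z,11E,13S)-13-[(tert-butyldimethylsilyl)oxy]-2-hydroxy-4,8,12-trimethylcyclotetradeca-3,7,11-trien-1-yl]prop-2-enoic acid | C=C1C(=O)O[C@H]2/C=C(\C)CC/C=C(/C)CC/C=C(\C)[C@@H](O[Si](C)(C)C(C)(C)C)C[C@@H]12 | intermediate
27 | cis-fused γ-lactone (through O2) of 2-[(1S,2S,3E,7Z,11E,13S)-2,13-dihydroxy-4,8,12-trimethylcyclotetradeca-3,7,11-trien-1-yl]prop-2-enoic acid | C=C1C(=O)O[C@H]2/C=C(\C)CC/C=C(/C)CC/C=C(\C)[C@@H](O)C[C@@H]12 | intermediate
28 | cis-fused γ-lactone (through O2) of 2-[(1S,2S,3E,7Z,11S,12S,13S)-11,12-epoxy-2,13-dihydroxy-4,8,12-trimethylcyclotetradeca-3,7-dien-1-yl]prop-2-enoic acid | C=C1C(=O)O[C@H]2/C=C(\C)CC/C=C(/C)CC[C@@H]3O[C@@]3(C)[C@@H](O)C[C@@H]12 | intermediate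
29 | (1S,2S,3E,7Z,11S,12R,13R)-13-acetoxy-11,12-epoxycembra-3,7,15(17)-trien-16,2-olide (CNP0146076.3) | C=C1C(=O)O[C@H]2/C=C(\C)CC/C=C(/C)CC[C@@H]3O[C@@]3(C)[C@H](OC(C)=O)C[C@@H]12 | target

**Step count and risks**

Total step count: 18. Longest linear sequence: 18 steps (1 → 29).

Steps most likely to fail:

1. Step 14 (proposed new method). What may go wrong: under catalytic electroreductive turnover the alkenylchromium species may be protonated or couple intermolecularly faster than the ring closes, or the chiral chromium complex may fail to control the C2 face. Fallback (known chemistry): from 21, the stoichiometric nickel/chromium macrocyclisation (CrCl2 in excess, NiCl2 cat., DMSO/THF, high dilution, rt, then PPTS) closes the ring under substrate control and should give lactone 23 together with its C2 epimer, the trans-fused lactone F1. F1 is saponified (LiOH, THF/H2O) to the C2-epimeric hydroxy acid F2, and Mitsunobu lactonisation of F2 (PPh3, DIAD, PhMe, 0 °C) inverts C2 and returns to 23.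

2. Step 18. What may go wrong: slow SN2 displacement at C13, which is flanked by the fully substituted epoxide carbon C12, so that elimination, epoxide participation or recovery of the alcohol competes. Fallback: from 28, oxidation with Dess–Martin periodinane (NaHCO3, DCM) gives the C13 epoxy ketone F3. Corey–Bakshi–Shibata reduction ((S)-2-methyl-CBS-oxazaborolidine, catecholborane, PhMe, −78 °C, with C12 as the large group) should give the (13R)-epoxy alcohol F4, and acetylation (Ac2O, DMAP, pyridine) returns to 29.

3. Step 13. What may go wrong: incomplete reduction of the nitronate, or epimerisation and aldol loss of the α-branched aldehyde during the aqueous titanium treatment. Fallback: from 19, reduction of the nitro group with SnCl2/PhSH/Et3N (MeCN, rt) stops at the aldoxime F5, and oxime exchange with aqueous glyoxylic acid (NaOAc, THF/H2O, rt) releases the aldehyde and returns to 21.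

**Further compounds**

F1 | step 14 | trans-fused γ-lactone, C2 epimer of 23 | O=C1O[C@@H]2/C=C(\C)CC/C=C(/C)CC/C=C(\C)[C@@H](O[Si](C)(C)C(C)(C)C)C[C@H]2C1
F2 | step 14 | 2-[(1S,2S,3E,7Z,11E,13S)-13-[(tert-butyldimethylsilyl)oxy]-2-hydroxy-4,8,12-trimethylcyclotetradeca-3,7,11-trien-1-yl]acetic acid | O[C@@H]1/C=C(\C)CC/C=C(/C)CC/C=C(\C)[C@@H](O[Si](C)(C)C(C)(C)C)C[C@H]1CC(=O)O
F3 | step 18 | C13 ketone of epoxy alcohol 28 | C=C1C(=O)O[C@H]2/C=C(\C)CC/C=C(/C)CC[C@@H]3O[C@@]3(C)C(=O)C[C@@H]12
F4 | step 18 | (13R)-epoxy alcohol, C13 epimer of 28 | C=C1C(=O)O[C@H]2/C=C(\C)CC/C=C(/C)CC[C@@H]3O[C@@]3(C)[C@H](O)C[C@@H]12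
F5 | step 13 | aldoxime of aldehyde 21 | I/C=C(\C)CC/C=C(/C)CC/C=C(\C)[C@@H](O[Si](C)(C)C(C)(C)C)C[C@@H](CC(=O)OC)C=NO
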